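**Strategy**

Ring C of the flavanone is opened at O1–C8a and C4–C4a. C8a and C4a are neighbouring carbons of ring A that carry the ether oxygen O1 and the acyl carbon C4, so ring A is introduced as an aryne: the hydroxyl oxygen of an (R)-β-hydroxy ester adds to one aryne carbon and the carbanion formed beside it acylates on the ester, closing ring C in one operation while the C2 centre, set earlier by asymmetric transfer hydrogenation, is untouched. The precursor is methyl (R)-3-hydroxy-3-(2,2-dimethyl-8-prenylchromen-6-yl)propanoate; the aryne carries MOM-protected oxygens at C5 and C7, the C5 oxygen steering regiochemistry before its reductive removal.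

Key step: step 9

Remark: flavanone numbering (O1, C2, C3, C4, C4a, C5 to C8, C8a) is used for rings A and C; "Chr" stands for the ring B unit 2,2-dimethyl-8-(3-methylbut-2-en-1-yl)-2H-chromen-6-yl.

Assumption: RuCl[(R,R)-TsDPEN](p-cymene) is taken to give the (R)-carbinol from the aryl β-keto ester, as it does from simple aryl alkyl ketones.

Design notes:
- The methyl ester and the free hydroxyl are kept on purpose. A more activated acyl group would let the alkoxide close a β-lactone, and with the free hydroxyl the annulation is base-neutral overall because methanol is the only by-product.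
- Both temporary oxygens are MOM ethers. They survive n-BuLi and fluoride, and the acetal peri to the C4 carbonyl can be removed alone by chelation, which shortens the endgame to four steps.

**Route**

Step 1
Reactants: 1 4-hydroxyacetophenone; 2 prenyl bromide
Product: 3 1-[4-hydroxy-3-(3-methylbut-2-en-1-yl)phenyl]ethan-1-one
Conditions: KOH (10% aq.), 2 added slowly, 0 °C → rt
Reagents that add atoms: none
Why: direct ortho-C-prenylation of the ambident phenoxide is favoured in water, where hydrogen bonding shields the oxygen, and the acetyl group blocks the para position, so the prenyl group can only enter ortho to the hydroxyl; the O-prenyl ether and the bis-prenylated material are removed by chromatography.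

Step 2
Reactants: 3 1-[4-hydroxy-3-(3-methylbut-2-en-1-yl)phenyl]ethan-1-one; 4 3-chloro-3-methylbut-1-yne
Product: 5 1-[4-(2-methylbut-3-yn-2-yloxy)-3-(3-methylbut-2-en-1-yl)phenyl]ethan-1-one
Conditions: DBU, CuCl2 (cat.), MeCN, 0 °C → rt
Reagents that add atoms: none
Why: copper-catalysed O-propargylation of a phenol with a tertiary propargylic chloride proceeds through a copper acetylide-derived electrophile and tolerates the ortho-substituted phenoxide, while ketone and prenyl group are inert.

Step 3
Reactants: 5 1-[4-(2-methylbut-3-yn-2-yloxy)-3-(3-methylbut-2-en-1-yl)phenyl]ethan-1-one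
Product: 7 1-[2,2-dimethyl-8-(3-methylbut-2-en-1-yl)-2H-chromen-6-yl]ethan-1-one (Chr–COCH3), via ortho-allenylphenol 6 (not isolated)
Conditions: PhNEt2, 190 °C
Reagents that add atoms: none
Why: thermal aromatic propargyl Claisen rearrangement to the only free ortho carbon gives allenylphenol 6, which closes to the 2,2-dimethyl-2H-chromene by 1,5-hydrogen shift and oxa-6π electrocyclisation.

Step 4
Reactants: 7 Chr–COCH3; 8 dimethyl carbonate
Product: 9 methyl 3-Chr-3-oxopropanoate
Conditions: NaH, 8 (excess), THF, reflux; then aq. HCl
Reagents that add atoms: none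
Why: crossed Claisen condensation of the methyl ketone enolate with dimethyl carbonate is driven to completion by deprotonation of the β-keto ester formed, and neither alkene reacts with NaH.

Step 5
Reactants: 9 methyl 3-Chr-3-oxopropanoate
Product: 10 methyl (3R)-3-Chr-3-hydroxypropanoate
Conditions: RuCl[(R,R)-TsDPEN](p-cymene) (1 mol %), HCO2H/Et3N (5:2), DMF, 40 °C
Reagents that add atoms: none
Why: Noyori-type asymmetric transfer hydrogenation delivers hydride to one face of the aryl ketone through the six-membered outer-sphere transition state in which the aryl ring lies against the p-cymene ligand, so the (R,R) catalyst should set the (R) carbinol centre, while ester and both alkenes are not reduced.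

Step 6
Reactants: 11 phloroglucinol
Product: 12 3,5-bis(methoxymethoxy)phenol
Conditions: MOMCl (2.1 equiv), i-Pr2NEt, DMF, 0 °C → rt
Reagents that add atoms: chloromethyl methyl ether, COCCl
Why: Williamson-type O-alkylation with the hard alkoxymethyl chloride occurs on oxygen and not on carbon, and with two equivalents the bis-ether is the main component of a statistical mixture from which it is separated by chromatography.

Step 7
Reactants: 12 3,5-bis(methoxymethoxy)phenol
Product: 13 2-bromo-3,5-bis(methoxymethoxy)phenol
Conditions: NBS (1.0 equiv), i-Pr2NH (10 mol %), CH2Cl2, −78 → 0 °C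
Reagents that add atoms: N-bromosuccinimide, O=C1CCC(=O)N1Br
Why: amine-catalysed electrophilic aromatic bromination delivers bromine ortho to the free hydroxyl through a hydrogen-bonded N-bromoamine, the two ortho positions are equivalent and the para position is shielded between two MOM-oxy groups, and one equivalent of NBS at low temperature limits double bromination.

Step 8
Reactants: 13 2-bromo-3,5-bis(methoxymethoxy)phenol
Product: 16 3,5-bis(methoxymethoxy)-2-(trimethylsilyl)phenyl trifluoromethanesulfonate, via aryl trimethylsilyl ether 14 (not isolated), via lithium silylphenolate 15 (not isolated)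
Conditions: HMDS, THF, 70 °C, evaporate; n-BuLi, THF, −100 → −78 °C; Tf2O, −78 °C
Reagents that add atoms: hexamethyldisilazane, C[Si](C)(C)N[Si](C)(C)C; trifluoromethanesulfonic anhydride, O=S(=O)(OS(=O)(=O)C(F)(F)F)C(F)(F)F
Why: O-silylation, bromine–lithium exchange and 1,3 O-to-C silyl migration (retro-Brook rearrangement, driven by turning an aryllithium into a phenoxide) place silicon on the carbon between the two oxygens, and phenoxide 15 is trapped as the triflate, the exchange at −100 °C being faster than MOM-directed ortho-lithiation.

Step 9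
Reactants: 10 methyl (3R)-3-Chr-3-hydroxypropanoate; 16 3,5-bis(methoxymethoxy)-2-(trimethylsilyl)phenyl trifluoromethanesulfonate
Product: 18 (2R)-2-Chr-5,7-bis(methoxymethoxy)chroman-4-one, via 3,5-bis(methoxymethoxy)benzyne 17 (not isolated)
Conditions: KF (3 equiv), 18-crown-6 (3 equiv), THF, −20 °C → rt; 16 (1.6 equiv) added over several hours
Reagents that add atoms: none
Why: Proposed new method: fluoride attacks silicon of 16 and triflate leaves to give aryne 17, the fluoride-activated hydroxyl of 10 adds as an alkoxide to the aryne carbon that becomes C8a, and the C4a carbanion so formed attacks the methyl ester through a six-membered transition state and expels methoxide, which takes up the hydroxyl proton as methanol. The closest known reaction types are the fluoride-mediated annulation of salicylate esters with ortho-silylaryl triflates to xanthones and the O–H insertion of aliphatic alcohols into arynes; the new element is an aliphatic β-hydroxy ester serving as oxygen nucleophile and acyl electrophile in the same event. Ring C closes by 6-exo-trig addition–elimination at the exocyclic ester carbonyl. No stereocentre is created, and C2 keeps its (R) configuration because the C2–O1 bond is never broken, provided the temperature stays low enough to avoid retro-aldol cleavage of 10 and base-induced opening of 18. The step needs attack of oxygen at C8a and not at C4a, which the MOM-oxy group on the carbon flanking the triple bond (the future C5) secures by polarising and distorting the aryne so that the nucleophile enters at the distal carbon and the charge develops beside the oxygen substituent. Acylation must also outrun protonation of the carbanion, which is why THF is used instead of acetonitrile and why the simple methyl ester is kept.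

Step 10
Reactants: 18 (2R)-2-Chr-5,7-bis(methoxymethoxy)chroman-4-one
Product: 19 (2R)-2-Chr-5-hydroxy-7-(methoxymethoxy)chroman-4-one
Conditions: MgBr2·OEt2 (3 equiv), Et2O/CH2Cl2, 0 °C → rt; then H2O
Reagents that add atoms: none
Why: chelation-controlled Lewis acid cleavage of an acetal, in which MgBr2 binds between the C4 carbonyl and the peri O5 oxygen so that bromide removes the methoxymethyl group from that oxygen only, while the remote C7 MOM ether, the alkenes and the C2 centre are untouched under non-basic conditions.

Step 11
Reactants: 19 (2R)-2-Chr-5-hydroxy-7-(methoxymethoxy)chroman-4-one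
Product: 20 (2R)-2-Chr-7-(methoxymethoxy)-4-oxochroman-5-yl trifluoromethanesulfonate
Conditions: Tf2O, pyridine, CH2Cl2, −20 → 0 °C
Reagents that add atoms: trifluoromethanesulfonic anhydride, O=S(=O)(OS(=O)(=O)C(F)(F)F)C(F)(F)F
Why: O-sulfonylation of the hydrogen-bonded C5 phenol needs the strong electrophile Tf2O, and pyridine is too weak a base to cause retro-oxa-Michael opening of ring C or enol triflate formation at low temperature.

Step 12
Reactants: 20 (2R)-2-Chr-7-(methoxymethoxy)-4-oxochroman-5-yl trifluoromethanesulfonate
Product: 21 (2R)-2-Chr-7-(methoxymethoxy)chroman-4-one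
Conditions: Pd(OAc)2 (5 mol %), 1,1'-bis(diphenylphosphino)ferrocene (dppf, 10 mol %), HCO2H (3 equiv), Et3N (2.5 equiv), DMF, 60 °C
Reagents that add atoms: none
Why: palladium-catalysed formate reduction of an aryl triflate, in which zerovalent palladium formed in situ from Pd(OAc)2 inserts into the electron-poor C5–O bond, formate exchange and loss of CO2 give an aryl palladium hydride and reductive elimination forms C5–H, while the trisubstituted alkene, the chromene alkene and the MOM ether are inert and the slight excess of formic acid keeps the medium from opening ring C.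

Step 13
Reactants: 21 (2R)-2-Chr-7-(methoxymethoxy)chroman-4-one
Product: 22 ent-abyssinone III, (2R)-2-Chr-7-hydroxychroman-4-one
Conditions: HCl (3 M aq.), MeOH, 40 °C
Reagents that add atoms: none
Why: acid-catalysed acetal exchange with methanol frees the C7 phenol, ring B has no free phenol beside the prenyl or chromene alkene so acid-induced cyclisation is not available, and the flavanone centre does not epimerise under mild acid.

**Compound list**

1 | 4-hydroxyacetophenone | CC(=O)c1ccc(O)cc1 | starting material
2 | prenyl bromide (1-bromo-3-methylbut-2-ene) | CC(C)=CCBr | starting material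
3 | 1-[4-hydroxy-3-(3-methylbut-2-en-1-yl)phenyl]ethan-1-one | CC(=O)c1ccc(O)c(CC=C(C)C)c1 | intermediate
4 | 3-chloro-3-methylbut-1-yne | CC(C)(Cl)C#C | starting material
5 | 1-[4-(2-methylbut-3-yn-2-yloxy)-3-(3-methylbut-2-en-1-yl)phenyl]ethan-1-one | CC(=O)c1ccc(OC(C)(C)C#C)c(CC=C(C)C)c1 | intermediate
6 | 1-[4-hydroxy-3-(3-methylbuta-1,2-dien-1-yl)-5-(3-methylbut-2-en-1-yl)phenyl]ethan-1-one (ortho-allenylphenol, not isolated) | CC(=O)c1cc(CC=C(C)C)c(O)c(C=C=C(C)C)c1 | intermediate
7 | 1-[2,2-dimethyl-8-(3-methylbut-2-en-1-yl)-2H-chromen-6-yl]ethan-1-one | CC(=O)c1cc(CC=C(C)C)c2OC(C)(C)C=Cc2c1 | intermediate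
8 | dimethyl carbonate | COC(=O)OC | starting material
9 | methyl 3-[2,2-dimethyl-8-(3-methylbut-2-en-1-yl)-2H-chromen-6-yl]-3-oxopropanoate | COC(=O)CC(=O)c1cc(CC=C(C)C)c2OC(C)(C)C=Cc2c1 | intermediate
10 | methyl (3R)-3-[2,2-dimethyl-8-(3-methylbut-2-en-1-yl)-2H-chromen-6-yl]-3-hydroxypropanoate | CC(C)=CCc1cc([C@H](O)CC(=O)OC)cc2c1OC(C)(C)C=C2 | intermediate
11 | phloroglucinol | Oc1cc(O)cc(O)c1 | starting material
12 | 3,5-bis(methoxymethoxy)phenol | COCOc1cc(O)cc(OCOC)c1 | intermediate
13 | 2-bromo-3,5-bis(methoxymethoxy)phenol | COCOc1cc(O)c(Br)c(OCOC)c1 | intermediate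
14 | [2-bromo-3,5-bis(methoxymethoxy)phenoxy]trimethylsilane (not isolated) | COCOc1cc(O[Si](C)(C)C)c(Br)c(OCOC)c1 | intermediate
15 | lithium 3,5-bis(methoxymethoxy)-2-(trimethylsilyl)phenolate (not isolated) | [Li+].COCOc1cc([O-])c([Si](C)(C)C)c(OCOC)c1 | intermediate
16 | 3,5-bis(methoxymethoxy)-2-(trimethylsilyl)phenyl trifluoromethanesulfonate | COCOc1cc(OCOC)c([Si](C)(C)C)c(OS(=O)(=O)C(F)(F)F)c1 | intermediate
17 | 3,5-bis(methoxymethoxy)benzyne, 1,2-didehydro-3,5-bis(methoxymethoxy)benzene (not isolated) | COCOC1=CC(OCOC)=CC#C1 | intermediate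
18 | (2R)-2-[2,2-dimethyl-8-(3-methylbut-2-en-1-yl)-2H-chromen-6-yl]-5,7-bis(methoxymethoxy)chroman-4-one | CC(C)=CCc1cc([C@H]2CC(=O)c3c(OCOC)cc(OCOC)cc3O2)cc2c1OC(C)(C)C=C2 | intermediate
19 | (2R)-2-[2,2-dimethyl-8-(3-methylbut-2-en-1-yl)-2H-chromen-6-yl]-5-hydroxy-7-(methoxymethoxy)chroman-4-one | CC(C)=CCc1cc([C@H]2CC(=O)c3c(O)cc(OCOC)cc3O2)cc2c1OC(C)(C)C=C2 | intermediate
20 | (2R)-2-[2,2-dimethyl-8-(3-methylbut-2-en-1-yl)-2H-chromen-6-yl]-7-(methoxymethoxy)-4-oxochroman-5-yl trifluoromethanesulfonate | CC(C)=CCc1cc([C@H]2CC(=O)c3c(OS(=O)(=O)C(F)(F)F)cc(OCOC)cc3O2)cc2c1OC(C)(C)C=C2 | intermediate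
21 | (2R)-2-[2,2-dimethyl-8-(3-methylbut-2-en-1-yl)-2H-chromen-6-yl]-7-(methoxymethoxy)chroman-4-one | CC(C)=CCc1cc([C@H]2CC(=O)c3ccc(OCOC)cc3O2)cc2c1OC(C)(C)C=C2 | intermediate
22 | ent-abyssinone III, (2R)-2-[2,2-dimethyl-8-(3-methylbut-2-en-1-yl)-2H-chromen-6-yl]-7-hydroxychroman-4-one | CC(C)=CCc1cc([C@H]2CC(=O)c3ccc(O)cc3O2)cc2c1OC(C)(C)C=C2 | target

**Step count and risks**

Total step count: 13.
Longest linear sequence: 10 steps (steps 1 to 5 and 9 to 13, from 4-hydroxyacetophenone). The aryne precursor branch (steps 6 to 8) joins at step 9.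

Steps most likely to fail:

1. Step 9 (Proposed new method). What may go wrong: protonation of the C4a carbanion before it acylates, which gives the uncyclised aryl ether and then loss of aryloxide by E1cB; retro-aldol fragmentation of the alkoxide of 10; or erosion of the C2 configuration through base-induced opening of ring C. The fallback uses known chemistry, forms C4–C4a first and then closes O1–C2 with inversion. It sets out from β-keto ester 9, which is reduced with the enantiomeric catalyst RuCl[(S,S)-TsDPEN](p-cymene) in HCO2H/Et3N to methyl (3S)-3-Chr-3-hydroxypropanoate F1. Treatment of this ester with MeNH(OMe)·HCl and i-PrMgCl in THF at −20 °C gives (3S)-3-Chr-3-hydroxy-N-methoxy-N-methylpropanamide F2. Commercial 4-bromoresorcinol is protected with MOMCl and i-Pr2NEt to give 1-bromo-2,4-bis(methoxymethoxy)benzene F3, whose aryllithium (n-BuLi, THF, −78 °C, in excess to allow for the free hydroxyl) adds to the Weinreb amide to give (3S)-1-[2,4-bis(methoxymethoxy)phenyl]-3-Chr-3-hydroxypropan-1-one F4. MgBr2·OEt2 removes the acetal beside the ketone by chelation and gives (3S)-3-Chr-3-hydroxy-1-[2-hydroxy-4-(methoxymethoxy)phenyl]propan-1-one F5. Intramolecular Mitsunobu etherification (PPh3, DIAD, THF, 0 °C) then closes ring C with inversion at the carbinol carbon and comes back to the route at 21, so that steps 10 to 12 are no longer needed. In this fallback the electron-rich benzylic carbinol may partly ionise, so the cyclisation is run cold and the enantiomeric purity of 21 is checked.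

2. Step 10. What may go wrong: loss of site selectivity, with both acetals cleaved or the peri acetal cleaved incompletely. The fallback replaces selective deprotection by global deprotection and selective reprotection. It sets out from 18, which is treated with HCl in MeOH at 40 °C to give (2R)-2-Chr-5,7-dihydroxychroman-4-one F6. The C7 hydroxyl, which is more acidic and not hydrogen-bonded to the carbonyl, is then protected alone with MOMCl (1.05 equiv) and i-Pr2NEt in CH2Cl2 at 0 °C, which comes back to the route at 19.

3. Step 7. What may go wrong: bromination at the carbon para to the hydroxyl, between the two acetals, or double bromination. The fallback replaces electrophilic substitution by directed ortho-metalation. It sets out from 12, which reacts with i-PrNCO and Et3N to give 3,5-bis(methoxymethoxy)phenyl N-isopropylcarbamate F7. In situ N-silylation (TBSOTf, TMEDA), lithiation with n-BuLi at −78 °C at the carbon flanked by the carbamate and a MOM ether, and quenching with TMSCl give 3,5-bis(methoxymethoxy)-2-(trimethylsilyl)phenyl N-isopropylcarbamate F8. One-pot carbamate cleavage (Et2NH, DBU, MeCN, 40 °C) and triflation of the phenoxide with PhNTf2 come back to the route at 16.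

**Further compounds**

F1 | step 9 | methyl (3S)-3-[2,2-dimethyl-8-(3-methylbut-2-en-1-yl)-2H-chromen-6-yl]-3-hydroxypropanoate | CC(C)=CCc1cc([C@@H](O)CC(=O)OC)cc2c1OC(C)(C)C=C2
F2 | step 9 | (3S)-3-[2,2-dimethyl-8-(3-methylbut-2-en-1-yl)-2H-chromen-6-yl]-3-hydroxy-N-methoxy-N-methylpropanamide | CC(C)=CCc1cc([C@@H](O)CC(=O)N(C)OC)cc2c1OC(C)(C)C=C2
F3 | step 9 | 1-bromo-2,4-bis(methoxymethoxy)benzene | COCOc1ccc(Br)c(OCOC)c1
F4 | step 9 | (3S)-1-[2,4-bis(methoxymethoxy)phenyl]-3-[2,2-dimethyl-8-(3-methylbut-2-en-1-yl)-2H-chromen-6-yl]-3-hydroxypropan-1-one | CC(C)=CCc1cc([C@@H](O)CC(=O)c3ccc(OCOC)cc3OCOC)cc2c1OC(C)(C)C=C2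
F5 | step 9 | (3S)-3-[2,2-dimethyl-8-(3-methylbut-2-en-1-yl)-2H-chromen-6-yl]-3-hydroxy-1-[2-hydroxy-4-(methoxymethoxy)phenyl]propan-1-one | CC(C)=CCc1cc([C@@H](O)CC(=O)c3ccc(OCOC)cc3O)cc2c1OC(C)(C)C=C2
F6 | step 10 | (2R)-2-[2,2-dimethyl-8-(3-methylbut-2-en-1-yl)-2H-chromen-6-yl]-5,7-dihydroxychroman-4-one | CC(C)=CCc1cc([C@H]2CC(=O)c3c(O)cc(O)cc3O2)cc2c1OC(C)(C)C=C2
F7 | step 7 | 3,5-bis(methoxymethoxy)phenyl N-isopropylcarbamate | CC(C)NC(=O)Oc1cc(OCOC)cc(OCOC)c1
F8 | step 7 | 3,5-bis(methoxymethoxy)-2-(trimethylsilyl)phenyl N-isopropylcarbamate | CC(C)NC(=O)Oc1cc(OCOC)cc(OCOC)c1[Si](C)(C)C
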